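The ring system is numbered as tetracyclo[8.2.1.0^{3,12}.0^{6,11}]tridecane: ring A (C1, C2, C3, C12), ring B (C3–C6, C11, C12), cyclopentane ring C (C1, C10, C11, C12, C13), ring D (C6–C11). Ring C carries at C10 the alkene carbon C9 of ring D. The route therefore builds rings A and B together with a six-membered ring in which C9 is a ketone between C10 and C11 (enone–alkene [2+2] photocycloaddition). Photochemical Wolff rearrangement of the C10-diazo C9-ketone then contracts this ring to ring C and leaves C9 as an exocyclic carbon on C10. Conjugate addition at C6 and ring-closing metathesis (C8=C9) finish ring D.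

Key step: step 15

Remark: the target SMILES is read literally, so H-6 is trans to H-11 (rings B and D trans-fused) and the ester at C7 is cis to C5. Target locants are used for all intermediates, and "ring C′" is the six-membered ring C1–C13–C10–C9–C11–C12 of compounds 15–24.

Step 1
Reactants: 1 methyl undec-10-enoate
Product: 2 methyl (9E)-undec-9-enoate
Conditions: [Cp*Ru(NCMe)(κ2-P,N-L)]PF6 (1 mol %; L = 4-tert-butyl-2-(diisopropylphosphanyl)-1-methylimidazole), acetone, 25 °C
Reagents that add atoms: none
Why: Catalytic one-position alkene transposition, in which the P,N ligand relays a single allylic proton so that the terminal alkene should move one carbon and settle as the (E)-alkene while the remote ester is untouched.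

Step 2
Reactants: 2 methyl (9E)-undec-9-enoate
Product: 3 (9E)-undec-9-enal
Conditions: i-Bu2AlH (1.05 equiv), CH2Cl2, −78 °C; aq. KNaC4H4O6
Reagents that add atoms: none
Why: Half-reduction of an ester, because the aluminium hemiacetal is stable at −78 °C and should collapse to the aldehyde only on work-up.

Step 3
Reactants: 3 (9E)-undec-9-enal; 4 vinylmagnesium bromide
Product: 5 (11E)-trideca-1,11-dien-3-ol (racemic)
Conditions: THF, −78 → 0 °C; aq. NH4Cl
Reagents that add atoms: none
Why: Grignard 1,2-addition gives the secondary allylic alcohol needed for the Claisen step, and its carbinol configuration is lost again in step 4.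

Step 4
Reactants: 5 (11E)-trideca-1,11-dien-3-ol; 6 triethyl orthoacetate
Product: 7 ethyl (4E,13E)-pentadeca-4,13-dienoate
Conditions: EtCO2H (5 mol %), 140 °C, ethanol distilled off
Reagents that add atoms: none
Why: Johnson–Claisen rearrangement through a chair transition state with the long chain equatorial, which should set the future C1=C2 alkene as (E) and add the two-carbon ester arm (C10, C9).

Step 5
Reactants: 7 ethyl (4E,13E)-pentadeca-4,13-dienoate; 8 ethyl acetate
Product: 9 ethyl (6E,15E)-3-oxoheptadeca-6,15-dienoate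
Conditions: LiN(i-Pr)2 (3.2 equiv), 8 (3 equiv), THF, −78 °C; then 7, −78 → 0 °C; AcOH
Reagents that add atoms: none
Why: Crossed Claisen condensation, in which excess lithium enolate of ethyl acetate acylates on ester 7 and the product is held as its β-keto ester enolate until the quench.

Step 6
Reactants: 9 ethyl (6E,15E)-3-oxoheptadeca-6,15-dienoate
Product: 10 ethyl 2-{2-[(3E,12E)-tetradeca-3,12-dien-1-yl]-1,3-dioxolan-2-yl}acetate
Conditions: HOCH2CH2OH, p-TsOH (cat.), benzene, reflux, azeotropic removal of water
Reagents that add atoms: ethane-1,2-diol, OCCO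
Why: Acid-catalysed ketalisation masks the future C9 ketone, so that C11 can later sit next to an enone without becoming doubly activated.

Step 7
Reactants: 10 ethyl 2-{2-[(3E,12E)-tetradeca-3,12-dien-1-yl]-1,3-dioxolan-2-yl}acetate
Product: 11 2-{2-[(3E,12E)-tetradeca-3,12-dien-1-yl]-1,3-dioxolan-2-yl}acetaldehyde
Conditions: i-Bu2AlH (1.05 equiv), toluene, −78 °C; aq. KNaC4H4O6
Reagents that add atoms: none
Why: Half-reduction of the ester as in step 2, helped by chelation of the aluminium hemiacetal to the dioxolane oxygen.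

Step 8
Reactants: 11 2-{2-[(3E,12E)-tetradeca-3,12-dien-1-yl]-1,3-dioxolan-2-yl}acetaldehyde; 12 methyl vinyl ketone
Product: 14 (4R)-4-{2-[(3E,12E)-tetradeca-3,12-dien-1-yl]-1,3-dioxolan-2-yl}cyclohex-2-en-1-one, via keto aldehyde 13 (not isolated)
Conditions: (S)-2-[methoxy(diphenyl)methyl]pyrrolidine (5 mol %), ethyl 3,4-dihydroxybenzoate (20 mol %), 12 (1.5 equiv), neat, 4 °C; then KOH (0.1 equiv), n-Bu4NOH (cat.), THF/H2O, 25 °C
Reagents that add atoms: none
Why: Organocatalytic Robinson annulation (enamine Michael addition, then aldol condensation), in which the diphenyl(methoxy)methyl group shields one face of the (E)-enamine so that C11 should form with the (R) configuration before base closes ring B.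

Step 9
Reactants: 14 (4R)-4-{2-[(3E,12E)-tetradeca-3,12-dien-1-yl]-1,3-dioxolan-2-yl}cyclohex-2-en-1-one
Product: 15 tricyclic keto ketal (rings A and B plus ring C′)
Conditions: hν (350 nm, Pyrex), degassed CH2Cl2 (5 mM), 0 °C
Reagents that add atoms: none
Why: Intramolecular enone–alkene [2+2] photocycloaddition through the enone triplet (C12–C1 bond first by 1,6-closure, then C3–C2), in which the three-atom tether from C11 forces addition to the enone face syn to it (H-1, H-3, H-11, H-12 all cis) and the 1,4-biradical should close with the side chain on the convex face of ring A.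

Step 10
Reactants: 15 tricyclic keto ketal
Product: 17 tricyclic C5=C6 enone, via silyl enol ether 16 (not isolated)
Conditions: LiN(i-Pr)2, Me3SiCl, THF, −78 °C; then Pd(OAc)2 (10 mol %), O2 (1 atm), DMSO, 25 °C
Reagents that add atoms: chlorotrimethylsilane, C[Si](C)(C)Cl (silyl group present in 16 only)
Why: Saegusa oxidation, with kinetic deprotonation at the C5 methylene instead of the cyclobutane methine C3 and palladium-mediated dehydrosilylation to the C5=C6 enone.

Step 11
Reactants: 17 tricyclic C5=C6 enone; 18 methyl but-3-enoate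
Product: 20 C4 enol triflate of the C6 Michael adduct, via lithium enolate 19 (not isolated)
Conditions: 18, LiN(i-Pr)2, THF/DMPU, −78 °C; then 17, −78 °C; then N-(5-chloropyridin-2-yl)triflimide, −78 → 0 °C; aq. NH4Cl
Reagents that add atoms: N-(5-chloropyridin-2-yl)-1,1,1-trifluoro-N-(trifluoromethylsulfonyl)methanesulfonamide, O=S(=O)(N(c1ccc(Cl)cn1)S(=O)(=O)C(F)(F)F)C(F)(F)F
Why: Michael addition of the lithium dienolate through its α-carbon, then O-sulfonylation of the regiodefined ketone enolate; the nucleophile should enter at C6 anti to the C11–C9 bond (H-6 trans to H-11), and an open transition state with the ester antiperiplanar to C5 and the hydrogen under ring B is expected to set C7.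

Step 12
Reactants: 20 C4 enol triflate
Product: 21 ring B alkene ester with C9 dioxolane
Conditions: Pd(OAc)2 (5 mol %), PPh3 (10 mol %), HCO2H, n-Bu3N, DMF, 60 °C
Reagents that add atoms: none
Why: Palladium-catalysed formate hydrogenolysis of the enol triflate replaces the C4–O bond by C–H and leaves the C4=C5 alkene of ring B in place.

Step 13
Reactants: 21 ring B alkene ester with C9 dioxolane
Product: 22 C9 ketone
Conditions: 1 M HCl, THF, 25 °C
Reagents that add atoms: water, O
Why: Acid hydrolysis of the dioxolane unmasks the C9 ketone once the enone is gone, so C11 is activated by this one carbonyl only and should keep its configuration.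

Step 14
Reactants: 22 C9 ketone
Product: 24 C10 diazo C9 ketone, via enaminone 23 (not isolated)
Conditions: t-BuOCH(NMe2)2, toluene, 90 °C; then TsN3, CH2Cl2, 0 → 25 °C
Reagents that add atoms: tert-butoxybis(dimethylamino)methane, CN(C)C(OC(C)(C)C)N(C)C (adds CH–NMe2, present in 23 only); p-toluenesulfonyl azide, Cc1ccc(cc1)S(=O)(=O)N=[N+]=[N-] (adds N2)
Why: Base-free aminomethylenation followed by diazo transfer to the enaminone, which can only engage the C10 methylene because C11 and the ester α-carbon C7 are methines.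

Step 15
Reactants: 24 C10 diazo C9 ketone
Product: 26 ring-contracted C9 N-methoxy-N-methylamide, via ketene 25 (not isolated)
Conditions: hν (λ > 300 nm, Pyrex), MeNH(OMe) (3 equiv), THF, 0 °C
Reagents that add atoms: N,O-dimethylhydroxylamine, CNOC
Why: Photolysis of the cyclic, s-cis-locked α-diazo ketone expels N2 with concerted 1,2-shift of C11 from C9 to C10 (Wolff rearrangement), giving the ring-contracted ketene 25, which the amine traps as the amide. The closest known reaction type is the Wolff ring contraction of 2-diazocycloalkanones to cycloalkanecarboxylic acid derivatives. No ring is closed by a cyclisation: ring C arises when ring C′ loses C9 from its perimeter and the C10–C11 bond forms. C11 migrates with retention, and the new centre C10 should be set when the amide enol is protonated on the convex face of the bicyclo[3.2.0]heptane (the face of H-1, H-11 and H-12), which places C9 cis to C6 and to ring A. The step needs a single migrating group and the shift to outrun carbene addition to the nearby alkenes: the diazo group can only be at C10, only C11 is attached to the carbonyl on the other side, the fixed s-cis geometry favours the concerted shift, and the alkenes and esters do not absorb above 300 nm.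

Step 16
Reactants: 26 ring-contracted C9 N-methoxy-N-methylamide
Product: 27 C9 aldehyde
Conditions: i-Bu2AlH (1.1 equiv), THF, −78 °C; aq. KNaC4H4O6, 0 °C
Reagents that add atoms: none
Why: Half-reduction of the N-methoxy-N-methylamide through its chelated aluminium aminal, which is expected to react ahead of the hindered C7 methyl ester and to release the aldehyde only on work-up.

Step 17
Reactants: 27 C9 aldehyde
Product: 28 C10 vinyl triene ester
Conditions: Ph3PCH3Br, KN(SiMe3)2, THF, −78 → 0 °C
Reagents that add atoms: methyltriphenylphosphonium bromide, C[P+](c1ccccc1)(c1ccccc1)c1ccccc1.[Br-] (adds CH2)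
Why: Wittig methylenation with the non-stabilised ylide at low temperature should convert the aldehyde into the vinyl group before the endo C10 centre can epimerise.

Step 18
Reactants: 28 C10 vinyl triene ester
Product: 29 methyl (1S,2S,3R,6S,7R,10R,11S,12S)-2-[(8E)-dec-8-en-1-yl]tetracyclo[8.2.1.0^{3,12}.0^{6,11}]trideca-4,8-diene-7-carboxylate
Conditions: first-generation Grubbs catalyst (PCy3)2Cl2Ru=CHPh (5 mol %), CH2Cl2 (5 mM), 40 °C
Reagents that add atoms: none
Why: Ring-closing metathesis of the two terminal vinyl groups forms C8=C9 and so ring D (trans-fused to ring B, cis-fused to ring C), and the less reactive first-generation catalyst is chosen to spare the ring B and side-chain alkenes.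

Compound list
1 | methyl undec-10-enoate | C=CCCCCCCCCC(=O)OC | starting material
2 | methyl (9E)-undec-9-enoate | C/C=C/CCCCCCCC(=O)OC | intermediate
3 | (9E)-undec-9-enal | C/C=C/CCCCCCCC=O | intermediate
4 | vinylmagnesium bromide | C=C[Mg]Br | starting material
5 | (11E)-trideca-1,11-dien-3-ol, racemic | C/C=C/CCCCCCCC(O)C=C | intermediate
6 | triethyl orthoacetate | CC(OCC)(OCC)OCC | starting material
7 | ethyl (4E,13E)-pentadeca-4,13-dienoate | C/C=C/CCCCCCC/C=C/CCC(=O)OCC | intermediate
8 | ethyl acetate | CC(=O)OCC | starting material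
9 | ethyl (6E,15E)-3-oxoheptadeca-6,15-dienoate | C/C=C/CCCCCCC/C=C/CCC(=O)CC(=O)OCC | intermediate
10 | ethyl 2-{2-[(3E,12E)-tetradeca-3,12-dien-1-yl]-1,3-dioxolan-2-yl}acetate | C/C=C/CCCCCCC/C=C/CCC1(CC(=O)OCC)OCCO1 | intermediate
11 | 2-{2-[(3E,12E)-tetradeca-3,12-dien-1-yl]-1,3-dioxolan-2-yl}acetaldehyde | C/C=C/CCCCCCC/C=C/CCC1(CC=O)OCCO1 | intermediate
12 | methyl vinyl ketone (but-3-en-2-one) | CC(=O)C=C | starting material
13 | (2R)-5-oxo-2-{2-[(3E,12E)-tetradeca-3,12-dien-1-yl]-1,3-dioxolan-2-yl}hexanal | C/C=C/CCCCCCC/C=C/CCC1(OCCO1)[C@@H](C=O)CCC(C)=O | intermediate (not isolated)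
14 | (4R)-4-{2-[(3E,12E)-tetradeca-3,12-dien-1-yl]-1,3-dioxolan-2-yl}cyclohex-2-en-1-one | C/C=C/CCCCCCC/C=C/CCC1(OCCO1)[C@H]2C=CC(=O)CC2 | intermediate
15 | tricyclic keto ketal: rings A and B fused to ring C′; C4 ketone; C9 as 1,3-dioxolane; (8E)-dec-8-enyl at C2; H-1, H-3, H-11, H-12 all cis; C2 chain trans to C4 and C13 | C/C=C/CCCCCCC[C@@H]1[C@H]2C(=O)CC[C@H]3C4(OCCO4)CC[C@@H]1[C@@H]23 | intermediate
16 | C4 trimethylsilyl enol ether (C4=C5) of 15 | C/C=C/CCCCCCC[C@@H]1[C@H]2C(O[Si](C)(C)C)=CC[C@H]3C4(OCCO4)CC[C@@H]1[C@@H]23 | intermediate (not isolated)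
17 | tricyclic enone: C4 ketone, C5=C6, otherwise as 15 | C/C=C/CCCCCCC[C@@H]1[C@H]2C(=O)C=C[C@H]3C4(OCCO4)CC[C@@H]1[C@@H]23 | intermediate
18 | methyl but-3-enoate | C=CCC(=O)OC | starting material
19 | lithium C4=C5 enolate carrying CH(CO2Me)CH=CH2 at C6 (H-6 trans to H-11) | C/C=C/CCCCCCC[C@@H]1[C@H]2C(O[Li])=C[C@H]([C@@H](C=C)C(=O)OC)[C@H]3C4(OCCO4)CC[C@@H]1[C@@H]23 | intermediate (not isolated)
20 | C4 enol triflate (C4=C5); C6 bears CH(CO2Me)CH=CH2 (C7, C8), with C6 and C7 configured as in the target | C/C=C/CCCCCCC[C@@H]1[C@H]2C(OS(=O)(=O)C(F)(F)F)=C[C@H]([C@@H](C=C)C(=O)OC)[C@H]3C4(OCCO4)CC[C@@H]1[C@@H]23 | intermediate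
21 | ring B alkene ester: C4=C5, C6 side chain CH(CO2Me)CH=CH2, C9 dioxolane in ring C′ | C/C=C/CCCCCCC[C@@H]1[C@H]2C=C[C@H]([C@@H](C=C)C(=O)OC)[C@H]3C4(OCCO4)CC[C@@H]1[C@@H]23 | intermediate
22 | C9 ketone corresponding to 21 | C/C=C/CCCCCCC[C@@H]1[C@H]2C=C[C@H]([C@@H](C=C)C(=O)OC)[C@H]3C(=O)CC[C@@H]1[C@@H]23 | intermediate
23 | C10 (dimethylamino)methylene C9 ketone | C/C=C/CCCCCCC[C@@H]1[C@H]2C=C[C@H]([C@@H](C=C)C(=O)OC)[C@H]3C(=O)C(=CN(C)C)C[C@@H]1[C@@H]23 | intermediate (not isolated)
24 | C10 diazo C9 ketone | C/C=C/CCCCCCC[C@@H]1[C@H]2C=C[C@H]([C@@H](C=C)C(=O)OC)[C@H]3C(=O)C(=[N+]=[N-])C[C@@H]1[C@@H]23 | intermediate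
25 | ring-contracted ketene (C10=C9=O; ring C formed) | C/C=C/CCCCCCC[C@@H]1[C@H]2C=C[C@H]([C@@H](C=C)C(=O)OC)[C@@H]3[C@H]2[C@H]1CC3=C=O | intermediate (not isolated)
26 | C9 N-methoxy-N-methylamide on C10 of ring C (H-10 cis to H-1, H-11, H-12) | C/C=C/CCCCCCC[C@@H]1[C@H]2C=C[C@H]([C@@H](C=C)C(=O)OC)[C@@H]3[C@H]2[C@H]1C[C@@H]3C(=O)N(C)OC | intermediate
27 | C9 aldehyde on C10 | C/C=C/CCCCCCC[C@@H]1[C@H]2C=C[C@H]([C@@H](C=C)C(=O)OC)[C@@H]3[C@H]2[C@H]1C[C@@H]3C=O | intermediate
28 | triene ester: vinyl at C10, CH(CO2Me)CH=CH2 at C6 | C/C=C/CCCCCCC[C@@H]1[C@H]2C=C[C@H]([C@@H](C=C)C(=O)OC)[C@@H]3[C@H]2[C@H]1C[C@@H]3C=C | intermediate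
29 | methyl (1S,2S,3R,6S,7R,10R,11S,12S)-2-[(8E)-dec-8-en-1-yl]tetracyclo[8.2.1.0^{3,12}.0^{6,11}]trideca-4,8-diene-7-carboxylate | C/C=C/CCCCCCC[C@@H]1[C@H]2C=C[C@H]3[C@@H]4[C@H]2[C@H]1C[C@@H]4C=C[C@H]3C(=O)OC | target

Total step count: 18. Longest linear sequence: 18 steps (1 → 29).

Steps most likely to fail

Step 11. The dienolate may add 1,2 to the C4 ketone instead of 1,4. The acidic C7–H may transfer its proton to the ketone enolate before O-sulfonylation, which would lose the regiodefined enolate. Facial control at C7 may also be poor.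

Step 9. With a three-atom tether the cycloaddition may give the bridged instead of the fused mode, and stereocontrol at C2 may be lost in the closure of the 1,4-biradical. The fallback sets out from 14 and comes back at 15. Iodination with I2 and pyridine in CH2Cl2 gives the 2-iodo enone F1, with the 4R centre untouched. Carbonylation with palladium diacetate, PPh3, CO and Et3N in MeOH gives the 2-methoxycarbonyl enone F2. This β-keto ester chromophore should undergo the intramolecular [2+2] photocycloaddition at longer wavelength or under triplet sensitisation, giving the C3-methoxycarbonyl tricyclic keto ketal F3. Krapcho dealkoxycarbonylation with LiCl in wet DMSO at 150 °C then restores H-3 with cis ring fusion and gives 15.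

Step 16. The hydride may also attack the C7 methyl ester, and the endo aldehyde may epimerise at C10 during work-up. The fallback sets out from 24 and comes back at 27, replacing steps 15 and 16. The Wolff rearrangement is run under irradiation above 300 nm in THF/water, so that the ketene is trapped as the C9 carboxylic acid F4. Oxalyl chloride with catalytic DMF in CH2Cl2 gives the C9 acid chloride F5. Lithium tri-tert-butoxyaluminium hydride in THF at −78 °C reduces the acid chloride to 27 and should leave the methyl ester alone.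

Further compounds
F1 | step 9 | 2-iodo enone | C/C=C/CCCCCCC/C=C/CCC1(OCCO1)[C@H]2C=C(I)C(=O)CC2
F2 | step 9 | 2-methoxycarbonyl enone | C/C=C/CCCCCCC/C=C/CCC1(OCCO1)[C@H]2C=C(C(=O)OC)C(=O)CC2
F3 | step 9 | C3-methoxycarbonyl tricyclic keto ketal | C/C=C/CCCCCCC[C@@H]1[C@@]2(C(=O)OC)C(=O)CC[C@H]3C4(OCCO4)CC[C@@H]1[C@@H]23
F4 | step 16 | C9 carboxylic acid | C/C=C/CCCCCCC[C@@H]1[C@H]2C=C[C@H]([C@@H](C=C)C(=O)OC)[C@@H]3[C@H]2[C@H]1C[C@@H]3C(=O)O
F5 | step 16 | C9 acid chloride | C/C=C/CCCCCCC[C@@H]1[C@H]2C=C[C@H]([C@@H](C=C)C(=O)OC)[C@@H]3[C@H]2[C@H]1C[C@@H]3C(=O)Cl
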